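**Plan**

1. Retrosynthesis: after removal of the silyl and benzyl groups, C5 (the OCH2 of the oxolane) and the hydroxymethyl carbon on C3 are raised to the carboxyl level. The O1–C5 bond is cut first (γ-lactone to γ-hydroxy ester), then C2–C3 (aldol, to 4-O-benzylvanillin), then the auxiliary C–N bond, then the C4–H bonds (hydrogenation) and the veratrylidene C=C (Stobbe, to veratraldehyde and dimethyl succinate).
2. Enabling feature: O1 on the benzylic carbon C2 lies γ to C5, and C5–C4–C3–CH2OH is a succinate chain carrying the veratryl group on C4 and the aryl carbinol on C3. At the diacid oxidation level the oxolane is a γ-aryl paraconic lactone, so the aldol oxygen can close the ring by acylating itself on the C5 ester.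
3. Forward: Stobbe condensation and asymmetric hydrogenation give the (R)-veratrylsuccinic half-ester, and its free acid is loaded onto an oxazolidinone. One boron aldol with the aldehyde joins the two aryl halves and the new hydroxyl lactonises, which forms the only ring with all three stereocentres in place.
4. The two carbonyl helpers are then taken down in turn (imide C=O to CH2OH, lactone C=O to CH2 through the lactol), and the two protecting groups come off last.
5. Stereochemistry: C4 from the ligand-controlled hydrogenation; C2 and C3 from the auxiliary-controlled syn-aldol (syn adduct gives the 2,3-trans ring; 3,4-cis follows from the two absolute controls). No later step breaks a bond at a stereocentre.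

Key step: step 4

Assumption: the (S,S)-antipode of Et-DuPhos is taken to deliver the (R)-acid 5, by analogy with simple itaconates; should the sense be the opposite, the (R,R)-ligand is used and nothing else changes.

**Step 1**
Reactants: 1 3,4-dimethoxybenzaldehyde; 2 dimethyl succinate
Product: 4 (E)-4-(3,4-dimethoxyphenyl)-3-(methoxycarbonyl)but-3-enoic acid, via Stobbe lactone 3 (not isolated)
Conditions: NaOMe (1.5 equiv), MeOH, reflux; then aq. HCl
Reagents that add atoms: none
Why: Stobbe condensation, in which the succinate enolate adds to the aldehyde, the alkoxide lactonises onto the second ester to the paraconic ester 3, and methoxide-induced E1cB opening of 3 should give the (E)-half-ester with the free acid on the CH2 arm; no stereocentre is formed.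

**Step 2**
Reactants: 4 (E)-4-(3,4-dimethoxyphenyl)-3-(methoxycarbonyl)but-3-enoic acid
Product: 5 (R)-4-(3,4-dimethoxyphenyl)-3-(methoxycarbonyl)butanoic acid
Conditions: [Rh(cod)((S,S)-Et-DuPhos)]OTf (0.5 mol %), H2 (5 bar), NaOMe (0.1 equiv), MeOH, rt
Reagents that add atoms: none
Why: asymmetric hydrogenation of an itaconate-type half-ester with a cationic monovalent rhodium bisphospholane catalyst, in which carboxylate and alkene chelate the metal and the C2-symmetric ligand selects the alkene face, so that the later C4 of the oxolane should be set as R.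

**Step 3**
Reactants: 5 (R)-4-(3,4-dimethoxyphenyl)-3-(methoxycarbonyl)butanoic acid; 6 (S)-4-benzyl-1,3-oxazolidin-2-one
Product: 8 methyl (2R)-4-[(4S)-4-benzyl-2-oxo-1,3-oxazolidin-3-yl]-2-(3,4-dimethoxybenzyl)-4-oxobutanoate, via mixed pivalic anhydride 7 (not isolated)
Conditions: t-BuCOCl (1.05 equiv), Et3N (2.5 equiv), THF, −20 °C; then LiCl (1.1 equiv), 6, −20 °C → rt
Reagents that add atoms: none
Why: N-acylation of the oxazolidinone through the mixed anhydride under LiCl/Et3N uses no strong base, so the stereocentre α to the methyl ester should not be enolised, and it installs the imide needed for soft, regioselective enolisation in step 4.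

**Step 4**
Reactants: 8 methyl (2R)-4-[(4S)-4-benzyl-2-oxo-1,3-oxazolidin-3-yl]-2-(3,4-dimethoxybenzyl)-4-oxobutanoate; 9 4-(benzyloxy)-3-methoxybenzaldehyde
Product: 12 (4S)-4-benzyl-3-{[(2S,3S,4R)-2-[4-(benzyloxy)-3-methoxyphenyl]-4-(3,4-dimethoxybenzyl)-5-oxooxolan-3-yl]carbonyl}-1,3-oxazolidin-2-one, via Z-boron enolate 10 (not isolated), via syn-aldol adduct 11 (not isolated)
Conditions: n-Bu2BOTf (1.15 equiv), i-Pr2NEt (1.3 equiv), CH2Cl2, 0 °C; 9, −78 → 0 °C; pH 7 buffer, MeOH, 30% H2O2, 0 °C; crude 11, PPTS (10 mol %), toluene, 50 °C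
Reagents that add atoms: none
Why: n-Bu2BOTf/i-Pr2NEt should enolise only the imide CH2 (boron activates the imide, the hindered ester α-CH stays untouched) to the Z-enolate 10, which adds to 9 through a closed chair (Zimmerman–Traxler) transition state with the oxazolidinone carbonyl turned away from boron and the (S)-benzyl group shielding one enolate face, giving the syn adduct 11 with the new centres 3S and 4S (later C3 and C2 of the oxolane). In 11 the benzylic oxygen (later O1) sits γ to the methyl ester carbon (later C5) along the succinate backbone, so it attacks that carbonyl and expels methanol in a 5-exo-trig acyl substitution that closes the γ-lactone and forms the O1–C5 bond; attack on the imide carbonyl would need a four-membered ring and does not compete. The closest known reaction type is the Evans syn-aldol of succinate-derived imides with γ-lactonisation to trans-paraconic acid derivatives, which is the controlled counterpart of the lactone stage of the Stobbe condensation. C2 and C3 are set by the auxiliary (the syn adduct maps onto the 2,3-trans lactone), C4 is carried in from step 2, and reagent control by the auxiliary is expected to override the small bias of the resident centre, whose two flanking groups (CO2Me and CH2Ar) are of similar size. The step needs regioselective enolisation, syn selectivity and ring closure without retro-aldol or benzylic ionisation, and these are secured by the imide acidity, the boron chair and the mild acid used for lactonisation.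

**Step 5**
Reactants: 12 (4S)-4-benzyl-3-{[(2S,3S,4R)-2-[4-(benzyloxy)-3-methoxyphenyl]-4-(3,4-dimethoxybenzyl)-5-oxooxolan-3-yl]carbonyl}-1,3-oxazolidin-2-one
Product: 14 (2S,3S,4R)-2-[4-(benzyloxy)-3-methoxyphenyl]-4-(3,4-dimethoxybenzyl)-5-oxooxolane-3-carboxylic acid, via peroxy acid 13 (not isolated)
Conditions: LiOH (2 equiv), 30% H2O2 (4 equiv), THF/H2O 3:1, 0 °C; aq. Na2SO3; aq. HCl to pH 2
Reagents that add atoms: hydrogen peroxide (as LiOOH), OO
Why: hydroperoxide cleavage of the N-acyl oxazolidinone, in which LiOOH attacks the exocyclic imide carbonyl even when hindered, sulfite reduces the peroxy acid 13, and any lactone opened by base recloses on acidification because at this oxidation level only the one γ-lactone can form.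

**Step 6**
Reactants: 14 (2S,3S,4R)-2-[4-(benzyloxy)-3-methoxyphenyl]-4-(3,4-dimethoxybenzyl)-5-oxooxolane-3-carboxylic acid
Product: 15 (3R,4R,5S)-5-[4-(benzyloxy)-3-methoxyphenyl]-3-(3,4-dimethoxybenzyl)-4-(hydroxymethyl)oxolan-2-one
Conditions: BH3·SMe2 (1.5 equiv), THF, 0 °C → rt; MeOH
Reagents that add atoms: none
Why: borane reduces the free carboxylic acid through its acyloxyborane much faster than the γ-lactone and without base, so the hydroxymethyl group should appear with the lactone (and the O1–C5 bond) intact and without translactonisation.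

**Step 7**
Reactants: 15 (3R,4R,5S)-5-[4-(benzyloxy)-3-methoxyphenyl]-3-(3,4-dimethoxybenzyl)-4-(hydroxymethyl)oxolan-2-one
Product: 16 (3R,4R,5S)-5-[4-(benzyloxy)-3-methoxyphenyl]-4-{[tert-butyl(diphenyl)silyl]oxymethyl}-3-(3,4-dimethoxybenzyl)oxolan-2-one
Conditions: t-BuPh2SiCl (1.2 equiv), imidazole (2 equiv), CH2Cl2, 0 °C → rt
Reagents that add atoms: tert-butyl(chloro)diphenylsilane, CC(C)(C)[Si](Cl)(c1ccccc1)c1ccccc1
Why: silylation of the primary alcohol under weakly basic conditions gives an acid-robust ether that stops the primary oxygen from competing for C5 (lactol or lactone isomerisation) in steps 8 and 9.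

**Step 8**
Reactants: 16 (3R,4R,5S)-5-[4-(benzyloxy)-3-methoxyphenyl]-4-{[tert-butyl(diphenyl)silyl]oxymethyl}-3-(3,4-dimethoxybenzyl)oxolan-2-one
Product: 17 (3R,4R,5S)-5-[4-(benzyloxy)-3-methoxyphenyl]-4-{[tert-butyl(diphenyl)silyl]oxymethyl}-3-(3,4-dimethoxybenzyl)oxolan-2-ol (anomeric mixture)
Conditions: i-Bu2AlH (1.2 equiv), CH2Cl2, −78 °C; aq. Rochelle salt
Reagents that add atoms: none
Why: partial reduction of a γ-lactone with i-Bu2AlH at −78 °C stops at the tetrahedral aluminate, which gives the lactol on work-up, while benzyl and silyl ethers are inert.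

**Step 9**
Reactants: 17 (3R,4R,5S)-5-[4-(benzyloxy)-3-methoxyphenyl]-4-{[tert-butyl(diphenyl)silyl]oxymethyl}-3-(3,4-dimethoxybenzyl)oxolan-2-ol
Product: 18 tert-butyl{[(2S,3R,4R)-2-[4-(benzyloxy)-3-methoxyphenyl]-4-(3,4-dimethoxybenzyl)oxolan-3-yl]methoxy}diphenylsilane
Conditions: Et3SiH (3 equiv), BF3·OEt2 (1.5 equiv), CH2Cl2, −78 °C; aq. NaHCO3 at −78 °C
Reagents that add atoms: none
Why: ionic deoxygenation of a lactol, in which BF3 ionises the anomeric C5–OH to the cyclic oxocarbenium ion and Et3SiH reduces it to the C5 methylene, should at −78 °C be much faster than ionisation of the benzylic C2–O1 bond or enolisation towards C4, so the three stereocentres persist.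

**Step 10**
Reactants: 18 tert-butyl{[(2S,3R,4R)-2-[4-(benzyloxy)-3-methoxyphenyl]-4-(3,4-dimethoxybenzyl)oxolan-3-yl]methoxy}diphenylsilane
Product: 19 [(2S,3R,4R)-2-[4-(benzyloxy)-3-methoxyphenyl]-4-(3,4-dimethoxybenzyl)oxolan-3-yl]methanol
Conditions: Bu4NF (1.5 equiv), AcOH (1.5 equiv), THF, 0 °C → rt
Reagents that add atoms: none
Why: fluoride cleavage of the silyl ether is driven by Si–F bond formation, and the acetic acid buffer keeps the medium from becoming basic.

**Step 11**
Reactants: 19 [(2S,3R,4R)-2-[4-(benzyloxy)-3-methoxyphenyl]-4-(3,4-dimethoxybenzyl)oxolan-3-yl]methanol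
Product: 20 4'-O-methyllariciresinol = [(2S,3R,4R)-2-(4-hydroxy-3-methoxyphenyl)-4-(3,4-dimethoxybenzyl)oxolan-3-yl]methanol
Conditions: H2 (1 atm), 10% Pd/C, EtOAc, rt
Reagents that add atoms: none
Why: hydrogenolysis of the aryl benzyl ether over Pd/C is fast at 1 atm in EtOAc and is stopped at full conversion, before the slower cleavage of the benzylic C2–O1 bond of the oxolane can set in.

**Compound list**

1 | 3,4-dimethoxybenzaldehyde | COc1ccc(C=O)cc1OC | starting material
2 | dimethyl succinate | COC(=O)CCC(=O)OC | starting material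
3 | methyl 2-(3,4-dimethoxyphenyl)-5-oxooxolane-3-carboxylate (Stobbe lactone, racemic, configuration not fixed) | COC(=O)C1CC(=O)OC1c1ccc(OC)c(OC)c1 | intermediate
4 | (E)-4-(3,4-dimethoxyphenyl)-3-(methoxycarbonyl)but-3-enoic acid | COC(=O)/C(CC(=O)O)=C/c1ccc(OC)c(OC)c1 | intermediate
5 | (R)-4-(3,4-dimethoxyphenyl)-3-(methoxycarbonyl)butanoic acid | COC(=O)[C@@H](CC(=O)O)Cc1ccc(OC)c(OC)c1 | intermediate
6 | (S)-4-benzyl-1,3-oxazolidin-2-one | O=C1N[C@@H](Cc2ccccc2)CO1 | starting material
7 | mixed pivalic anhydride of 5, (R)-configured | COC(=O)[C@@H](CC(=O)OC(=O)C(C)(C)C)Cc1ccc(OC)c(OC)c1 | intermediate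
8 | methyl (2R)-4-[(4S)-4-benzyl-2-oxo-1,3-oxazolidin-3-yl]-2-(3,4-dimethoxybenzyl)-4-oxobutanoate | COC(=O)[C@@H](CC(=O)N1[C@@H](Cc2ccccc2)COC1=O)Cc1ccc(OC)c(OC)c1 | intermediate
9 | 4-(benzyloxy)-3-methoxybenzaldehyde | COc1cc(C=O)ccc1OCc1ccccc1 | starting material
10 | methyl (2R,3Z)-4-[(4S)-4-benzyl-2-oxo-1,3-oxazolidin-3-yl]-4-[(dibutylboranyl)oxy]-2-(3,4-dimethoxybenzyl)but-3-enoate (Z-boron enolate) | CCCCB(CCCC)O/C(N1[C@@H](Cc2ccccc2)COC1=O)=C\[C@@H](Cc1ccc(OC)c(OC)c1)C(=O)OC | intermediate
11 | methyl (2R,3S,4S)-3-{[(4S)-4-benzyl-2-oxo-1,3-oxazolidin-3-yl]carbonyl}-4-[4-(benzyloxy)-3-methoxyphenyl]-2-(3,4-dimethoxybenzyl)-4-hydroxybutanoate (syn-aldol adduct) | COc1cc([C@@H](O)[C@@H](C(=O)N2[C@@H](Cc3ccccc3)COC2=O)[C@@H](Cc2ccc(OC)c(OC)c2)C(=O)OC)ccc1OCc1ccccc1 | intermediate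
12 | (4S)-4-benzyl-3-{[(2S,3S,4R)-2-[4-(benzyloxy)-3-methoxyphenyl]-4-(3,4-dimethoxybenzyl)-5-oxooxolan-3-yl]carbonyl}-1,3-oxazolidin-2-one | COc1cc([C@H]2OC(=O)[C@H](Cc3ccc(OC)c(OC)c3)[C@@H]2C(=O)N2[C@@H](Cc3ccccc3)COC2=O)ccc1OCc1ccccc1 | intermediate
13 | (2S,3S,4R)-2-[4-(benzyloxy)-3-methoxyphenyl]-4-(3,4-dimethoxybenzyl)-5-oxooxolane-3-carboperoxoic acid | COc1cc([C@H]2OC(=O)[C@H](Cc3ccc(OC)c(OC)c3)[C@@H]2C(=O)OO)ccc1OCc1ccccc1 | intermediate
14 | (2S,3S,4R)-2-[4-(benzyloxy)-3-methoxyphenyl]-4-(3,4-dimethoxybenzyl)-5-oxooxolane-3-carboxylic acid | COc1cc([C@H]2OC(=O)[C@H](Cc3ccc(OC)c(OC)c3)[C@@H]2C(=O)O)ccc1OCc1ccccc1 | intermediate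
15 | (3R,4R,5S)-5-[4-(benzyloxy)-3-methoxyphenyl]-3-(3,4-dimethoxybenzyl)-4-(hydroxymethyl)oxolan-2-one | COc1cc([C@H]2OC(=O)[C@H](Cc3ccc(OC)c(OC)c3)[C@@H]2CO)ccc1OCc1ccccc1 | intermediate
16 | (3R,4R,5S)-5-[4-(benzyloxy)-3-methoxyphenyl]-4-{[tert-butyl(diphenyl)silyl]oxymethyl}-3-(3,4-dimethoxybenzyl)oxolan-2-one | COc1cc([C@H]2OC(=O)[C@H](Cc3ccc(OC)c(OC)c3)[C@@H]2CO[Si](c2ccccc2)(c2ccccc2)C(C)(C)C)ccc1OCc1ccccc1 | intermediate
17 | (3R,4R,5S)-5-[4-(benzyloxy)-3-methoxyphenyl]-4-{[tert-butyl(diphenyl)silyl]oxymethyl}-3-(3,4-dimethoxybenzyl)oxolan-2-ol (anomeric mixture) | COc1cc([C@H]2OC(O)[C@H](Cc3ccc(OC)c(OC)c3)[C@@H]2CO[Si](c2ccccc2)(c2ccccc2)C(C)(C)C)ccc1OCc1ccccc1 | intermediate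
18 | tert-butyl{[(2S,3R,4R)-2-[4-(benzyloxy)-3-methoxyphenyl]-4-(3,4-dimethoxybenzyl)oxolan-3-yl]methoxy}diphenylsilane | COc1cc([C@H]2OC[C@H](Cc3ccc(OC)c(OC)c3)[C@@H]2CO[Si](c2ccccc2)(c2ccccc2)C(C)(C)C)ccc1OCc1ccccc1 | intermediate
19 | [(2S,3R,4R)-2-[4-(benzyloxy)-3-methoxyphenyl]-4-(3,4-dimethoxybenzyl)oxolan-3-yl]methanol | COc1cc([C@H]2OC[C@H](Cc3ccc(OC)c(OC)c3)[C@@H]2CO)ccc1OCc1ccccc1 | intermediate
20 | 4'-O-methyllariciresinol, [(2S,3R,4R)-2-(4-hydroxy-3-methoxyphenyl)-4-(3,4-dimethoxybenzyl)oxolan-3-yl]methanol | COc1cc([C@H]2OC[C@H](Cc3ccc(OC)c(OC)c3)[C@@H]2CO)ccc1O | target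

**Step count and risks**

Total: 11 steps. Longest linear sequence: 11 steps (1 and 2 to 20); 6 and 9 are purchased and enter in steps 3 and 4.

Steps most likely to fail:

1. Step 4. What may go wrong: the resident centre of 8 may work against the auxiliary and lower the facial selectivity, the ester α-CH may be partly enolised (loss of configuration at the later C4), or ring closure may stall at the open adduct. Fallback (sets out from 4 and 6, comes back at 12): the ring-forming aldol is run before the C4 centre exists. The unsaturated Stobbe acid 4 is coupled with 6 as in step 3, through the unsaturated mixed pivalic anhydride F1, to the β,γ-unsaturated imide F2. n-Bu2BOTf/i-Pr2NEt gives the boron dienolate F3, which adds to 9 at its α-carbon to the unsaturated syn-aldol adduct F4. Lactonisation with PPTS gives the benzylidene lactone imide F5. Hydrogenation of its exocyclic alkene (H2, 5% Pd/C poisoned with Ph2S, EtOAc, so that the aryl benzyl ether and the benzylic lactone C–O bond stay) from the face opposite the C3 acyl group should give 12. C4 is then set by the ring (substrate control) and step 2 is not needed.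

2. Step 9. What may go wrong: BF3 may ionise the benzylic C2–O1 bond (epimerisation at C2 or reductive ring opening), or the oxocarbenium ion may enolise and lose the C4 configuration. Fallback (sets out from 16, comes back at 18): the O1–C5 bond is closed at the alcohol oxidation level instead. LiBH4 (THF, 0 °C → rt) reduces lactone 16 to the 1,4-diol F6. Mitsunobu cyclodehydration (PPh3, DIAD, THF, 0 °C) activates the primary hydroxyl, and the benzylic hydroxyl displaces it (5-exo-tet, retention at C2) to give 18.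

3. Step 5. What may go wrong: hydroxide may attack the ring carbonyl of the hindered imide (endocyclic cleavage of the auxiliary), or base may epimerise C3. Fallback (sets out from 12, comes back at 15): the auxiliary is removed by reduction and not by hydrolysis. NaBH4 in THF/H2O at 0 °C reduces the exocyclic imide carbonyl directly to the hydroxymethyl group, the γ-lactone being slower, and gives 15 in one step; acid 14 is bypassed and no new compound is made.

**Further compounds**

F1 | step 4 | (E)-4-(3,4-dimethoxyphenyl)-3-(methoxycarbonyl)but-3-enoic pivalic anhydride (unsaturated mixed pivalic anhydride) | COC(=O)/C(CC(=O)OC(=O)C(C)(C)C)=C/c1ccc(OC)c(OC)c1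
F2 | step 4 | methyl (2E)-2-{2-[(4S)-4-benzyl-2-oxo-1,3-oxazolidin-3-yl]-2-oxoethyl}-3-(3,4-dimethoxyphenyl)prop-2-enoate (β,γ-unsaturated imide) | COC(=O)/C(CC(=O)N1[C@@H](Cc2ccccc2)COC1=O)=C/c1ccc(OC)c(OC)c1
F3 | step 4 | Z-dibutylboron dienolate of F2 (boron dienolate) | CCCCB(CCCC)O/C(N1[C@@H](Cc2ccccc2)COC1=O)=C\C(C(=O)OC)=C/c1ccc(OC)c(OC)c1
F4 | step 4 | methyl (2E)-2-{(1S,2S)-1-{[(4S)-4-benzyl-2-oxo-1,3-oxazolidin-3-yl]carbonyl}-2-[4-(benzyloxy)-3-methoxyphenyl]-2-hydroxyethyl}-3-(3,4-dimethoxyphenyl)prop-2-enoate (unsaturated syn-aldol adduct) | COc1cc([C@@H](O)[C@@H](C(=O)N2[C@@H](Cc3ccccc3)COC2=O)/C(=C\c2ccc(OC)c(OC)c2)C(=O)OC)ccc1OCc1ccccc1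
F5 | step 4 | (4S)-4-benzyl-3-{[(2S,3S,4E)-2-[4-(benzyloxy)-3-methoxyphenyl]-4-(3,4-dimethoxybenzylidene)-5-oxooxolan-3-yl]carbonyl}-1,3-oxazolidin-2-one (benzylidene lactone imide) | COc1cc([C@H]2OC(=O)/C(=C/c3ccc(OC)c(OC)c3)[C@@H]2C(=O)N2[C@@H](Cc3ccccc3)COC2=O)ccc1OCc1ccccc1
F6 | step 9 | (1S,2R,3R)-1-[4-(benzyloxy)-3-methoxyphenyl]-2-{[tert-butyl(diphenyl)silyl]oxymethyl}-3-(3,4-dimethoxybenzyl)butane-1,4-diol (1,4-diol) | COc1cc([C@@H](O)[C@@H](CO[Si](c2ccccc2)(c2ccccc2)C(C)(C)C)[C@H](CO)Cc2ccc(OC)c(OC)c2)ccc1OCc1ccccc1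
F0 | step 5 | none | none
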